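The 1,2-dioxane (C5, C6, C7, C8 and the two peroxide oxygens; cembrane numbering) is not closed by C–O bond formation but grown from the cyclobutane C5–C6–C7–C8. A cobalt-generated alkoxy radical at C5 of a 1-alkenylcyclobutanol cleaves the C5–C8 bond, because C8 is fully substituted and C5 becomes an enone carbonyl, and O2 fills the gap. This one operation installs the peroxide, enlarges the carbocycle from twelve to fourteen members and leaves a bridgehead hemiperketal that is reduced in the last step. The precursor is a twelve-membered carbocycle fused to the cyclobutanol and already carrying the cis α-methylene lactone, both E-alkenes and the C9 acetate.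

Key step: step 16

Remarks on the chemistry (assumptions):
- Cembrane numbering is used: C1 (lactone ring-fusion CH), C2, C3=C4(Me), C5 (O), C6, C7, C8 (Me, O), C9 (OAc), C10, C11, C12(Me)=C13, C14 (lactone O–CH), C15 (=C17H2), C16 (C=O). The target is (1S,3E,5S,8R,9S,12E,14S).
- The configurations at C5 and C8 of the cyclobutane intermediates are erased in step 16. C5 of compound 21 is therefore drawn without configuration; both epimers converge.
- For the two ligand-controlled steps (6 and 14), the ligand enantiomer is the one that gives the configuration stated.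

Step 1
Reactants: 1 geraniol
Product: 2 geranyl tert-butyldimethylsilyl ether
Conditions: TBSCl, imidazole, DMF, 0 °C to rt
Reagents that add atoms: tert-butyldimethylsilyl chloride, CC(C)(C)[Si](C)(C)Cl
Why: Silylation of the primary allylic alcohol gives a protecting group that should survive the oxidation, ylide and Grignard steps ahead.

Step 2
Reactants: 2 geranyl tert-butyldimethylsilyl ether
Product: 3 6,7-epoxygeranyl tert-butyldimethylsilyl ether (racemic)
Conditions: mCPBA, NaHCO3, CH2Cl2, −20 to 0 °C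
Reagents that add atoms: 3-chloroperoxybenzoic acid, O=C(OO)c1cccc(Cl)c1
Why: Prilezhaev epoxidation should take the remote, more electron-rich trisubstituted alkene rather than the one deactivated by the allylic oxygen; the new stereocentre is removed in step 3.

Step 3
Reactants: 3 6,7-epoxygeranyl tert-butyldimethylsilyl ether
Product: 4 (4E)-6-(tert-butyldimethylsilyloxy)-4-methylhex-4-enal
Conditions: H5IO6, THF/Et2O, 0 °C
Reagents that add atoms: none
Why: Periodic acid opens the epoxide at its tertiary carbon and cleaves the diol (Malaprade glycol cleavage) to the aldehyde and acetone, the epoxide oxygen staying on the aldehyde carbon.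

Step 4
Reactants: 4 (4E)-6-(tert-butyldimethylsilyloxy)-4-methylhex-4-enal; 5 ethyl 2-(triphenylphosphoranylidene)propanoate
Product: 6 ethyl (2E,6E)-8-(tert-butyldimethylsilyloxy)-2,6-dimethylocta-2,6-dienoate
Conditions: CH2Cl2, rt to 40 °C
Reagents that add atoms: none
Why: Wittig olefination with a stabilised ylide should give the (E)-2-methyl enoate, which fixes the alkene geometry used in step 6.

Step 5
Reactants: 6 ethyl (2E,6E)-8-(tert-butyldimethylsilyloxy)-2,6-dimethylocta-2,6-dienoate
Product: 7 1-[(2E,6E)-8-(tert-butyldimethylsilyloxy)-6-methylocta-2,6-dien-2-yl]cyclopropan-1-ol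
Conditions: EtMgBr (3 equiv), Ti(OiPr)4 (0.5 equiv), THF, 0 °C to rt
Reagents that add atoms: ethylmagnesium bromide, CC[Mg]Br
Why: Kulinkovich cyclopropanation: the titanacyclopropane formed from two ethyl groups adds twice to the ester carbonyl, and the α-methyl and β-alkyl groups of the enoate should suppress ligand exchange with the conjugated alkene.

Step 6
Reactants: 7 1-[(2E,6E)-8-(tert-butyldimethylsilyloxy)-6-methylocta-2,6-dien-2-yl]cyclopropan-1-ol
Product: 9 (2S)-2-[(1S,4E)-6-(tert-butyldimethylsilyloxy)-1-hydroxy-4-methylhex-4-en-1-yl]-2-methylcyclobutan-1-one, via epoxy cyclopropanol 8 (not isolated)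
Conditions: WO2(acac)2 (5 mol %), chiral bis-hydroxamic acid ligand (6 mol %), 30% aq. H2O2 (1.1 equiv), NaCl, CH2Cl2, rt
Reagents that add atoms: hydrogen peroxide, OO
Why: Hydroxyl-directed catalytic asymmetric epoxidation should touch only the alkene next to the cyclopropanol and set C9 under ligand control, after which the epoxide undergoes strain-driven semipinacol ring expansion, the cyclopropane bond migrating to C8 anti to the breaking C–O bond.

Step 7
Reactants: 9 (2S)-2-[(1S,4E)-6-(tert-butyldimethylsilyloxy)-1-hydroxy-4-methylhex-4-en-1-yl]-2-methylcyclobutan-1-one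
Product: 10 (1S,4E)-6-(tert-butyldimethylsilyloxy)-4-methyl-1-[(1S)-1-methyl-2-oxocyclobutyl]hex-4-en-1-yl acetate
Conditions: Ac2O, pyridine, DMAP (cat.), CH2Cl2, 0 °C to rt
Reagents that add atoms: acetic anhydride, CC(=O)OC(C)=O
Why: Acylation installs the C9 acetate of the target early and blocks retro-aldol cleavage; C8 carries no hydrogen, so β-elimination cannot occur.

Step 8
Reactants: 10 (1S,4E)-6-(tert-butyldimethylsilyloxy)-4-methyl-1-[(1S)-1-methyl-2-oxocyclobutyl]hex-4-en-1-yl acetate
Product: 11 (1S,4E)-6-hydroxy-4-methyl-1-[(1S)-1-methyl-2-oxocyclobutyl]hex-4-en-1-yl acetate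
Conditions: HF·pyridine, pyridine, THF, 0 °C
Reagents that add atoms: none
Why: Fluoride-mediated desilylation should free the primary allylic alcohol without touching the acetate or the ketone.

Step 9
Reactants: 11 (1S,4E)-6-hydroxy-4-methyl-1-[(1S)-1-methyl-2-oxocyclobutyl]hex-4-en-1-yl acetate
Product: 12 (1S,4E)-4-methyl-1-[(1S)-1-methyl-2-oxocyclobutyl]-6-oxohex-4-en-1-yl acetate
Conditions: Dess–Martin periodinane, NaHCO3, CH2Cl2, rt
Reagents that add atoms: none
Why: Buffered Dess–Martin oxidation should give the (E)-enal and leave the β-acetoxy cyclobutanone intact.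

Step 10
Reactants: 13 pent-3-yn-1-ol
Product: 14 (3E)-4-iodopent-3-en-1-ol
Conditions: Cp2Zr(H)Cl (2.2 equiv), THF, rt; then I2, 0 °C
Reagents that add atoms: iodine, II
Why: syn-Hydrozirconation places zirconium on the methyl-bearing alkyne carbon after equilibration, and iododezirconation with retention should give the (E)-iodoalkene.

Step 11
Reactants: 14 (3E)-4-iodopent-3-en-1-ol
Product: 15 (3E)-4-iodopent-3-enal
Conditions: Dess–Martin periodinane, NaHCO3, CH2Cl2, 0 °C; used crude
Reagents that add atoms: none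
Why: Buffered Dess–Martin oxidation gives the β,γ-unsaturated aldehyde without base that would move the double bond into conjugation.

Step 12
Reactants: 15 (3E)-4-iodopent-3-enal; 16 methyl propiolate
Product: 17 methyl (5E)-3-hydroxy-6-iodo-2-methylidenehept-5-enoate (racemic)
Conditions: iBu2AlH, NMO, THF, 0 °C (with 16); then 15, 0 °C to rt
Reagents that add atoms: none
Why: Hydroalumination of the propiolate gives an α-aluminoacrylate that adds to the aldehyde (vinylalumination, a Morita–Baylis–Hillman equivalent) fast enough to avoid isomerisation of the skipped aldehyde.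

Step 13
Reactants: 17 methyl (5E)-3-hydroxy-6-iodo-2-methylidenehept-5-enoate
Product: 18 methyl (2Z,5E)-2-(bromomethyl)-6-iodohepta-2,5-dienoate
Conditions: NBS, Me2S, CH2Cl2, −20 to 0 °C
Reagents that add atoms: N-bromosuccinimide, O=C1CCC(=O)N1Br
Why: The alkoxysulfonium salt is displaced by bromide in the SN2' sense (Corey–Kim-type allylic bromination) to give the thermodynamically preferred (Z)-2-(bromomethyl)enoate.

Step 14
Reactants: 12 (1S,4E)-4-methyl-1-[(1S)-1-methyl-2-oxocyclobutyl]-6-oxohex-4-en-1-yl acetate; 18 methyl (2Z,5E)-2-(bromomethyl)-6-iodohepta-2,5-dienoate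
Product: 20 (4S,5S)-5-{(1E,5S)-5-acetoxy-2-methyl-5-[(1S)-1-methyl-2-oxocyclobutyl]pent-1-en-1-yl}-4-[(2E)-3-iodobut-2-en-1-yl]-3-methylidenedihydrofuran-2(3H)-one, via hydroxy ester 19 (not isolated)
Conditions: CrCl2 (10 mol %), chiral carbazole bis(oxazoline) ligand (12 mol %), Mn powder, Cp2ZrCl2, THF, rt; aqueous work-up; then TsOH·H2O (cat.), CH2Cl2, rt
Reagents that add atoms: none
Why: Catalytic asymmetric Nozaki–Hiyama 2-(alkoxycarbonyl)allylation: the allylchromium species (trivalent chromium), with C2 cis to the metal-bearing CH2, adds to the aldehyde through a chair transition state to give the syn adduct and hence the cis lactone, the ligand selecting the aldehyde face (14S, and with it 1S), while the hindered ketone and, in the absence of nickel, the alkenyl iodide stay untouched.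

Step 15
Reactants: 20 (4S,5S)-5-{(1E,5S)-5-acetoxy-2-methyl-5-[(1S)-1-methyl-2-oxocyclobutyl]pent-1-en-1-yl}-4-[(2E)-3-iodobut-2-en-1-yl]-3-methylidenedihydrofuran-2(3H)-one
Product: 21 (1S,3E,8S,9S,12E,14S)-9-acetoxy-5-hydroxy-5,8-cyclocembra-3,12,15(17)-trien-16,14-olide (C5 epimers)
Conditions: CrCl2 (10 equiv), NiCl2 (2 mol %), DMSO/THF, rt, 2 mM, slow addition
Reagents that add atoms: none
Why: Nozaki–Hiyama–Kishi reaction: zerovalent nickel inserts into the C–I bond, transmetalation gives the alkenylchromium species with retained E geometry, and this should add to the cyclobutanone, whose strain relief on rehybridisation makes it far more electrophilic than an ordinary ketone; the configuration formed at C5 is without consequence.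

Step 16
Reactants: 21 (1S,3E,8S,9S,12E,14S)-9-acetoxy-5-hydroxy-5,8-cyclocembra-3,12,15(17)-trien-16,14-olide
Product: 23 (1S,3E,5S,8R,9S,12E,14S)-9-acetoxy-5-hydroxy-5,8-epidioxycembra-3,12,15(17)-trien-16,14-olide, via hydroperoxy enone 22 (not isolated)
Conditions: Co(acac)2 (20 mol %), O2 (1 atm), MeCN, 40 °C
Reagents that add atoms: dioxygen, O=O
Why: Oxygenation of Co(acac)2 gives a trivalent cobalt species that exchanges onto the tertiary alcohol; homolysis of the Co–O bond gives the C5 alkoxy radical, β-scission of the strained C5–C8 bond gives the C5 enone and the tertiary C8 radical, O2 is captured at C8, and the resulting hydroperoxide 22 adds to the C5 carbonyl. The closest known reaction is the cobalt-catalysed aerobic ring expansion of secondary and tertiary cyclobutanols to 1,2-dioxan-3-ols. The four-membered ring C5–C6–C7–C8 becomes the six-membered ring C5–C6–C7–C8–O–O by radical ring opening followed by 6-exo-trig addition of the hydroperoxide oxygen to the carbonyl group, and the carbocycle grows from twelve to fourteen members at the same time. C8 is set by the face of O2 capture: the C9–OAc bond aligns with the singly occupied orbital and O2 should enter anti to it along the extended C7–C10 segment, which corresponds to 8R, while C5 is a bridgehead of the new bicyclo[10.2.2] skeleton whose hydroxyl can only point outward. The step needs scission toward C8 and not toward C6, which the tertiary radical and the conjugated ketone secure, and O2 capture faster than any transannular radical addition, which the O2-saturated medium secures; no hydride source is present, so the alkenes and the α-methylene lactone should not be hydroperoxidised.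

Step 17
Reactants: 23 (1S,3E,5S,8R,9S,12E,14S)-9-acetoxy-5-hydroxy-5,8-epidioxycembra-3,12,15(17)-trien-16,14-olide
Product: 24 (1S,3E,5S,8R,9S,12E,14S)-9-acetoxy-5,8-epidioxycembra-3,12,15(17)-trien-16,14-olide (target)
Conditions: Et3SiH (5 equiv), BF3·OEt2 (2 equiv), CH2Cl2, −78 to −40 °C
Reagents that add atoms: none
Why: Ionic reduction of the hemiperketal through the peroxycarbenium ion (as for lactols and peroxyketals): hydride can reach the bridgehead cation of the bicyclo[10.2.2] skeleton only from the outer face, which gives 5S with C4 and C9 cis on the dioxane, and the charge on the oxygen-bearing carbon should favour attack at C5 over C3.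

Compound list
1 | geraniol, (2E)-3,7-dimethylocta-2,6-dien-1-ol | CC(C)=CCC/C(C)=C/CO | starting material
2 | tert-butyl{[(2E)-3,7-dimethylocta-2,6-dien-1-yl]oxy}dimethylsilane | CC(C)=CCC/C(C)=C/CO[Si](C)(C)C(C)(C)C | intermediate
3 | tert-butyl{[(2E)-5-(3,3-dimethyloxiran-2-yl)-3-methylpent-2-en-1-yl]oxy}dimethylsilane (racemic) | CC1(C)OC1CC/C(C)=C/CO[Si](C)(C)C(C)(C)C | intermediate
4 | (4E)-6-(tert-butyldimethylsilyloxy)-4-methylhex-4-enal | O=CCC/C(C)=C/CO[Si](C)(C)C(C)(C)C | intermediate
5 | ethyl 2-(triphenylphosphoranylidene)propanoate | CCOC(=O)C(C)=P(c1ccccc1)(c1ccccc1)c1ccccc1 | starting material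
6 | ethyl (2E,6E)-8-(tert-butyldimethylsilyloxy)-2,6-dimethylocta-2,6-dienoate | CCOC(=O)/C(C)=C/CC/C(C)=C/CO[Si](C)(C)C(C)(C)C | intermediate
7 | 1-[(2E,6E)-8-(tert-butyldimethylsilyloxy)-6-methylocta-2,6-dien-2-yl]cyclopropan-1-ol | OC1(CC1)/C(C)=C/CC/C(C)=C/CO[Si](C)(C)C(C)(C)C | intermediate
8 | 1-{(2R,3S)-3-[(3E)-5-(tert-butyldimethylsilyloxy)-3-methylpent-3-en-1-yl]-2-methyloxiran-2-yl}cyclopropan-1-ol | OC1(CC1)[C@]2(C)O[C@H]2CC/C(C)=C/CO[Si](C)(C)C(C)(C)C | intermediate (not isolated)
9 | (2S)-2-[(1S,4E)-6-(tert-butyldimethylsilyloxy)-1-hydroxy-4-methylhex-4-en-1-yl]-2-methylcyclobutan-1-one | O=C1CC[C@@]1(C)[C@@H](O)CC/C(C)=C/CO[Si](C)(C)C(C)(C)C | intermediate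
10 | (1S,4E)-6-(tert-butyldimethylsilyloxy)-4-methyl-1-[(1S)-1-methyl-2-oxocyclobutyl]hex-4-en-1-yl acetate | O=C1CC[C@@]1(C)[C@@H](OC(C)=O)CC/C(C)=C/CO[Si](C)(C)C(C)(C)C | intermediate
11 | (1S,4E)-6-hydroxy-4-methyl-1-[(1S)-1-methyl-2-oxocyclobutyl]hex-4-en-1-yl acetate | O=C1CC[C@@]1(C)[C@@H](OC(C)=O)CC/C(C)=C/CO | intermediate
12 | (1S,4E)-4-methyl-1-[(1S)-1-methyl-2-oxocyclobutyl]-6-oxohex-4-en-1-yl acetate | O=C1CC[C@@]1(C)[C@@H](OC(C)=O)CC/C(C)=C/C=O | intermediate
13 | pent-3-yn-1-ol | CC#CCCO | starting material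
14 | (3E)-4-iodopent-3-en-1-ol | C/C(I)=C\CCO | intermediate
15 | (3E)-4-iodopent-3-enal | C/C(I)=C\CC=O | intermediate
16 | methyl propiolate | C#CC(=O)OC | starting material
17 | methyl (5E)-3-hydroxy-6-iodo-2-methylidenehept-5-enoate (racemic) | C=C(C(=O)OC)C(O)C/C=C(\C)I | intermediate
18 | methyl (2Z,5E)-2-(bromomethyl)-6-iodohepta-2,5-dienoate | COC(=O)/C(CBr)=C/C/C=C(\C)I | intermediate
19 | methyl (3S,4S,5E,9S)-9-acetoxy-4-hydroxy-3-[(2E)-3-iodobut-2-en-1-yl]-6-methyl-9-[(1S)-1-methyl-2-oxocyclobutyl]-2-methylidenenon-5-enoate | COC(=O)C(=C)[C@H](C/C=C(\C)I)[C@@H](O)/C=C(\C)CC[C@H](OC(C)=O)[C@]1(C)CCC1=O | intermediate (not isolated)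
20 | (4S,5S)-5-{(1E,5S)-5-acetoxy-2-methyl-5-[(1S)-1-methyl-2-oxocyclobutyl]pent-1-en-1-yl}-4-[(2E)-3-iodobut-2-en-1-yl]-3-methylidenedihydrofuran-2(3H)-one | C=C1C(=O)O[C@@H](/C=C(\C)CC[C@H](OC(C)=O)[C@]2(C)CCC2=O)[C@H]1C/C=C(\C)I | intermediate
21 | (1S,3E,8S,9S,12E,14S)-9-acetoxy-5-hydroxy-5,8-cyclocembra-3,12,15(17)-trien-16,14-olide (C5 epimers; twelve-membered carbocycle fused to the 1-alkenylcyclobutanol) | C=C1C(=O)O[C@H]2/C=C(\C)CC[C@H](OC(C)=O)[C@]3(C)CCC3(O)/C(C)=C/C[C@@H]12 | intermediate
22 | (1S,3E,8R,9S,12E,14S)-9-acetoxy-8-hydroperoxy-5-oxocembra-3,12,15(17)-trien-16,14-olide | C=C1C(=O)O[C@H]2/C=C(\C)CC[C@H](OC(C)=O)[C@](C)(OO)CCC(=O)/C(C)=C/C[C@@H]12 | intermediate (not isolated)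
23 | (1S,3E,5S,8R,9S,12E,14S)-9-acetoxy-5-hydroxy-5,8-epidioxycembra-3,12,15(17)-trien-16,14-olide | C=C1C(=O)O[C@H]2/C=C(\C)CC[C@H](OC(C)=O)[C@@]3(C)CC[C@](O)(OO3)/C(C)=C/C[C@@H]12 | intermediate
24 | (1S,3E,5S,8R,9S,12E,14S)-9-acetoxy-5,8-epidioxycembra-3,12,15(17)-trien-16,14-olide | C=C1C(=O)O[C@H]2/C=C(\C)CC[C@H](OC(C)=O)[C@@]3(C)CC[C@H](OO3)/C(C)=C/C[C@@H]12 | target

Total step count: 17.
Longest linear sequence: 13 steps (steps 1 to 9, then 14 to 17).

Steps most likely to fail

1. Step 16. What may go wrong: the planar C8 radical takes up O2 on both faces, or mainly on the face syn to the C9 acetate, because only this neighbouring group and the ring conformation bias the capture. The fallback uses a bulkier shielding group at C9 and introduces the acetate last; it sets out from 9 and comes back at 24. TBSOTf and 2,6-lutidine convert 9 into the bis-silyl ether F1. HF·pyridine at 0 °C removes only the primary allylic silyl group to give alcohol F2, and Dess–Martin oxidation gives enal F3. Coupling with 18 under the conditions of step 14 gives, by way of hydroxy ester F4, the lactone F5, and ring closure as in step 15 gives cyclobutanol F6. The ring expansion as in step 16 then passes through hydroperoxy enone F7 to hemiperketal F8, the silyloxy group now shielding its face of the radical more strongly. Reduction as in step 17 gives silyl ether F9, HF·pyridine at rt gives alcohol F10, and Ac2O with pyridine and DMAP gives 24.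

2. Step 15. What may go wrong: addition of the alkenylchromium intermediate to the hindered ketone is slower than its protonation or its intermolecular reaction, so that the C–I bond is only reduced or oligomers form. The fallback makes the C4–C5 bond first and closes the ring at C1–C14 instead; it sets out from 10 and 14 and comes back at 21. NaH and 4-methoxybenzyl chloride convert 14 into the ether F11. Iodine–lithium exchange (t-BuLi, Et2O, −78 °C), transmetalation with CeCl3 and addition to the ketone of 10 give cyclobutanol F12. DDQ gives alcohol F13, Dess–Martin oxidation gives aldehyde F14, and vinylalumination with 16 as in step 12 gives allylic alcohol F15. MsCl and Et3N followed by LiBr give bromide F16 without electrophilic bromine, HF·pyridine gives alcohol F17, and MnO2 gives enal F18. CrCl2 in THF at high dilution (with the ligand of step 14 if substrate control is not sufficient) closes the ring by intramolecular allylation to hydroxy ester F19, which lactonises with PPTS to 21.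

3. Step 17. What may go wrong: under the strong Lewis acid the free hemiperketal opens to the hydroperoxy enone and fragments by heterolysis of the O–O bond with a 1,2-shift (Criegee- or Hock-type), or hydride is delivered to C3 of the conjugated cation. The fallback uses a covalent leaving group and catalytic ionisation; it sets out from 23 and comes back at 24. Ac2O, pyridine and DMAP give the peroxyketal acetate F20, which is reduced with Et3SiH and catalytic Sc(OTf)3 in CH2Cl2 at −40 °C to 24.

Further compounds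
F1 | step 16 | (2S)-2-[(1S,4E)-1,6-bis(tert-butyldimethylsilyloxy)-4-methylhex-4-en-1-yl]-2-methylcyclobutan-1-one | O=C1CC[C@@]1(C)[C@@H](O[Si](C)(C)C(C)(C)C)CC/C(C)=C/CO[Si](C)(C)C(C)(C)C
F2 | step 16 | (2S)-2-[(1S,4E)-1-(tert-butyldimethylsilyloxy)-6-hydroxy-4-methylhex-4-en-1-yl]-2-methylcyclobutan-1-one | O=C1CC[C@@]1(C)[C@@H](O[Si](C)(C)C(C)(C)C)CC/C(C)=C/CO
F3 | step 16 | (2E,6S)-6-(tert-butyldimethylsilyloxy)-3-methyl-6-[(1S)-1-methyl-2-oxocyclobutyl]hex-2-enal | O=C1CC[C@@]1(C)[C@@H](O[Si](C)(C)C(C)(C)C)CC/C(C)=C/C=O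
F4 | step 16 | 9-O-(tert-butyldimethylsilyl) analogue of hydroxy ester 19 | COC(=O)C(=C)[C@H](C/C=C(\C)I)[C@@H](O)/C=C(\C)CC[C@H](O[Si](C)(C)C(C)(C)C)[C@]1(C)CCC1=O
F5 | step 16 | 9-O-(tert-butyldimethylsilyl) analogue of lactone 20 | C=C1C(=O)O[C@@H](/C=C(\C)CC[C@H](O[Si](C)(C)C(C)(C)C)[C@]2(C)CCC2=O)[C@H]1C/C=C(\C)I
F6 | step 16 | 9-O-(tert-butyldimethylsilyl) analogue of cyclobutanol 21 (C5 epimers) | C=C1C(=O)O[C@H]2/C=C(\C)CC[C@H](O[Si](C)(C)C(C)(C)C)[C@]3(C)CCC3(O)/C(C)=C/C[C@@H]12
F7 | step 16 | 9-O-(tert-butyldimethylsilyl) analogue of hydroperoxy enone 22 | C=C1C(=O)O[C@H]2/C=C(\C)CC[C@H](O[Si](C)(C)C(C)(C)C)[C@](C)(OO)CCC(=O)/C(C)=C/C[C@@H]12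
F8 | step 16 | 9-O-(tert-butyldimethylsilyl) analogue of hemiperketal 23 | C=C1C(=O)O[C@H]2/C=C(\C)CC[C@H](O[Si](C)(C)C(C)(C)C)[C@@]3(C)CC[C@](O)(OO3)/C(C)=C/C[C@@H]12
F9 | step 16 | 9-O-(tert-butyldimethylsilyl)-9-deacetyl 24 | C=C1C(=O)O[C@H]2/C=C(\C)CC[C@H](O[Si](C)(C)C(C)(C)C)[C@@]3(C)CC[C@H](OO3)/C(C)=C/C[C@@H]12
F10 | step 16 | 9-deacetyl 24 (9-hydroxy compound) | C=C1C(=O)O[C@H]2/C=C(\C)CC[C@H](O)[C@@]3(C)CC[C@H](OO3)/C(C)=C/C[C@@H]12
F11 | step 15 | 1-({[(3E)-4-iodopent-3-en-1-yl]oxy}methyl)-4-methoxybenzene | C/C(I)=C\CCOCc1ccc(OC)cc1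
F12 | step 15 | 1-alkenylcyclobutanol from 10 and F11 (C9 acetate, C14 silyl ether, C1 4-methoxybenzyl ether; C5 epimers) | OC1(/C(C)=C/CCOCc2ccc(OC)cc2)CC[C@@]1(C)[C@@H](OC(C)=O)CC/C(C)=C/CO[Si](C)(C)C(C)(C)C
F13 | step 15 | C1 primary alcohol from F12 | OC1(/C(C)=C/CCO)CC[C@@]1(C)[C@@H](OC(C)=O)CC/C(C)=C/CO[Si](C)(C)C(C)(C)C
F14 | step 15 | C1 aldehyde from F13 | OC1(/C(C)=C/CC=O)CC[C@@]1(C)[C@@H](OC(C)=O)CC/C(C)=C/CO[Si](C)(C)C(C)(C)C
F15 | step 15 | 2-methylidene-3-hydroxy ester from F14 (C1 carbinol epimers) | OC1(/C(C)=C/CC(O)C(=C)C(=O)OC)CC[C@@]1(C)[C@@H](OC(C)=O)CC/C(C)=C/CO[Si](C)(C)C(C)(C)C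
F16 | step 15 | (Z)-2-(bromomethyl)enoate from F15 | OC1(/C(C)=C/C/C=C(\CBr)C(=O)OC)CC[C@@]1(C)[C@@H](OC(C)=O)CC/C(C)=C/CO[Si](C)(C)C(C)(C)C
F17 | step 15 | C14 allylic alcohol from F16 | OC1(/C(C)=C/C/C=C(\CBr)C(=O)OC)CC[C@@]1(C)[C@@H](OC(C)=O)CC/C(C)=C/CO
F18 | step 15 | C14 enal from F17 | OC1(/C(C)=C/C/C=C(\CBr)C(=O)OC)CC[C@@]1(C)[C@@H](OC(C)=O)CC/C(C)=C/C=O
F19 | step 15 | macrocyclic syn hydroxy ester (seco-lactone of 21) | COC(=O)C(=C)[C@@H]1C/C=C(\C)C2(O)CC[C@@]2(C)[C@@H](OC(C)=O)CC/C(C)=C/[C@@H]1O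
F20 | step 17 | 5-O-acetyl 23 (peroxyketal acetate) | C=C1C(=O)O[C@H]2/C=C(\C)CC[C@H](OC(C)=O)[C@@]3(C)CC[C@](OC(C)=O)(OO3)/C(C)=C/C[C@@H]12
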